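(The numbers in the tables were computed on assumed constants, and the scatter is random.)

At early times the teal flask, where free catalyst turns substrate and partner into target and released group, held 13.1 % target at 1.00 h; the violet flask, more dilute, held 10.7 % at 1.00 h.

common to all: free catalyst 0.5 mol%
- teal: substrate 0.40 M; partner 1.5 equiv; the very flask that is asked about, followed so far
- violet: substrate 0.27 M; partner 1.5 equiv; run made earlier
- flask: substrate 0.40 M; partner 1.50 equiv; time 20 h

| run | time / h | target / % |
|---|---|---|
| teal | 1.00 | 13.1 |
| teal | 1.50 | 17.8 |
| teal | 2.50 | 23.2 |
| teal | 4.00 | 22.2 |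
| teal | 8.00 | 14.6 |
| teal | 12.0 | 13.7 |
| violet | 0.500 | 4.5 |
| violet | 1.00 | 10.7 |
| violet | 1.33 | 12.2 |
| violet | 2.00 | 16.9 |
| violet | 2.50 | 18.1 |
| violet | 3.00 | 19.5 |

(scatter of a reading: 0.5 percentage points)

- target, in percent of the substrate first charged, at 20 h
- what to do for the largest gain in target; "none" if nothing gains more than 2 percentage points (gamma / zeta / eta / epsilon / none)
- target present, in percent of the substrate first charged, after zeta
- target present, in percent of the substrate first charged, after eta

- gamma: at 20 h add free catalyst, 100 % of the amount charged, then wait 10 h
- zeta: change nothing and wait 10 h more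
- eta: at 20 h take out 90 % of the released group then present, then wait 10 h
- epsilon: at 20 h add partner, 100 % of the amount charged, then wait 10 h

- the volume of additions can be left aside
- what was read earlier has a scatter of 0.5 percentage points, one standard deviation

The teal curve bent over and peaked in the readings at 23.2 % at 2.50 h. It then fell and flattened, so I read the fall from three evenly spaced readings. Successive drops were:

d₁ = 22.2 % − 14.6 % = 7.6 percentage points

d₂ = 14.6 % − 13.7 % = 0.9 points

If each drop shrinks by the same factor, the curve runs into a level, and the distance from it decays exponentially:

τ = (8.00 h − 4.00 h) / ln(d₁/d₂) = 1.87 h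

level = 13.7 % − d₂²/(d₁ − d₂) = 13.6 %

I call 1.87 h the fall lifetime: the time in which the target's distance from its level shrinks by a factor of e. It is a rough reading, since d₂ stands against a scatter of 0.5 points.

The teal flask at 20 h lies 4.27 fall lifetimes past the last reading, so I committed to 13.6 % for now. The further 10 h is 5.33 lifetimes, so I expected zeta to give the same level, and any change made at 20 h to have time to show. The readings did not separate the other options for me.

The forecast gave 13.4 % at 20 h, a little below my level, and 13.3 % after zeta. It chose eta, with 19 % after it, holding that the flat level “suggests a balance rather than simple sequential loss”.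

    partner + free catalyst ⇌ catalyst intermediate A (K = 18.0 L mol⁻¹, k = 9400 L mol⁻¹ h⁻¹)
    substrate + catalyst intermediate A ⇌ catalyst intermediate B (K = 0.620 L mol⁻¹, k = 14000 L mol⁻¹ h⁻¹)
    catalyst intermediate B ⇌ released group + catalyst intermediate C (K = 0.360 M, k = 250 h⁻¹)
    catalyst intermediate C → free catalyst + target (k = 110 h⁻¹)
    target + free catalyst ⇌ isomer of the product + free catalyst, rate k5*[free catalyst]*[target] forward; the back reaction follows from the equilibrium constant (K = 1.30, k = 150 L mol⁻¹ h⁻¹)
    partner → decomposed reagent (k = 0.740 h⁻¹)

The teal flask gave 13.7 % at 20 h, and the best option was epsilon, a gain of 8.9 points against 0 points for eta. At 20.0 h [partner], the limiting reagent, stood at 0 % of its charge, with 68.5 % of the substrate free. Over the 5.33 fall lifetimes of zeta the target stayed at 13.7 %. Taking the fall lifetime as inverse to the loading of free catalyst, I estimate it for the neighbouring flask with 1.2 mol% free catalyst at 0.781 h, so that flask's 20 h spans 25.6 of them, and that flask held 21.5 % target beside 28.0 % isomer of the product.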